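The target is cut at C11=C12 and C11'=C12' into two C15 tributylphosphonium salts and the C10 trienedial. Both ring units come from one enol triflate. Everything rests on ring A: its C5,C6-diol is cis and lies anti to O3, and C6 is allylic to C7=C8 while C1, C5 and C9 carry no hydrogen. The key step therefore converts the anti 5,6-epoxide of a C15 dienoate, with CO2 and zerovalent palladium, into the cis-fused five-membered 5,6-carbonate. One operation swaps the strained oxirane for both carbinol C–O bonds with retention at C6. The precursor is the silyl-protected (3S,5R,6S)-epoxy dienoate, made by Sharpless epoxidation and Horner–Wadsworth–Emmons extension.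

Key step: step 10

Remark: carotenoid numbering is used throughout. Unprimed atoms belong to the triol half (ring A) and primed atoms to the acetylenic half (ring B).
Assumption: enynol 20 and dialdehyde 25 are taken as purchasable, and the two reductases are used as recombinant catalysts. All polyene steps run under argon in dim light.

Step 1
Reactants: 1 ketoisophorone
Product: 2 (6R)-levodione
Conditions: ene-reductase OYE2 (recombinant), NADP+ (cat.), glucose dehydrogenase, D-glucose, KH2PO4/K2HPO4 buffer pH 7, 30 °C
Reagents that add atoms: none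
Why: Enzymatic asymmetric conjugate reduction (old yellow enzyme type ene-reductase): reduced flavin should deliver hydride to C3 and the active-site tyrosine should protonate C2 from the opposite face, which sets the methyl-bearing centre as R and leaves both carbonyl groups intact.

Step 2
Reactants: 2 (6R)-levodione
Product: 3 (4R,6R)-actinol
Conditions: levodione reductase (Corynebacterium aquaticum M-13, recombinant), NAD+ (cat.), glucose dehydrogenase, D-glucose, KH2PO4/K2HPO4 buffer pH 7, 30 °C
Reagents that add atoms: none
Why: Enzymatic carbonyl reduction by a short-chain dehydrogenase: only the unhindered C4 ketone fits the active site, the C1 ketone being screened by three flanking methyl groups, and hydride transfer from NADH to one carbonyl face should set C4 as R, the centre that becomes C3 of ring A and C3' of ring B.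

Step 3
Reactants: 3 (4R,6R)-actinol
Product: 4 (4R,6R)-4-(tert-butyldimethylsilyloxy)-2,2,6-trimethylcyclohexanone
Conditions: TBSCl, imidazole, DMF, rt
Reagents that add atoms: tert-butyldimethylsilyl chloride, CC(C)(C)[Si](C)(C)Cl
Why: Imidazole-promoted silylation of a secondary alcohol, which masks O3 for the base, hydride and palladium steps ahead and touches no stereocentre.

Step 4
Reactants: 4 silyl-protected actinol
Product: 6 (4R)-4-(tert-butyldimethylsilyloxy)-2,6,6-trimethylcyclohex-1-enyl triflate, via lithium enolate 5 (not isolated)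
Conditions: LDA, THF, −78 to 0 °C; PhNTf2, 0 °C to rt
Reagents that add atoms: N-phenylbis(trifluoromethanesulfonimide), O=S(=O)(N(c1ccccc1)S(=O)(=O)C(F)(F)F)C(F)(F)F; LDA, [Li+].CC(C)[N-]C(C)C (lithium in 5 only)
Why: Enolate O-triflation: C2 is quaternary so deprotonation can occur only at C6, the enolate oxygen attacks a sulfonyl group of the triflimide, the C6 centre is erased on purpose and C4 is untouched.

Step 5
Reactants: 6 enol triflate
Product: 7 methyl (4R)-4-(tert-butyldimethylsilyloxy)-2,6,6-trimethylcyclohex-1-enecarboxylate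
Conditions: Pd(OAc)2 (cat.), PPh3, Et3N, CO (1 atm), MeOH–DMF, 60 °C
Reagents that add atoms: carbon monoxide, [C-]#[O+]; methanol, CO
Why: Palladium-catalysed alkoxycarbonylation of a vinyl triflate (oxidative addition, CO insertion, methanolysis of the acyl complex) installs C7 on the tetrasubstituted alkene without affecting the silyl ether.

Step 6
Reactants: 7 methyl ester
Product: 8 [(4R)-4-(tert-butyldimethylsilyloxy)-2,6,6-trimethylcyclohex-1-enyl]methanol
Conditions: i-Bu2AlH, CH2Cl2, −78 to 0 °C; aq. potassium sodium tartrate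
Reagents that add atoms: none
Why: 1,2-Reduction of a conjugated ester with a neutral aluminium hydride gives the allylic alcohol needed as the handle for directed epoxidation, and the silyl ether is inert.

Step 7
Reactants: 8 ring allylic alcohol
Product: 9 anti-epoxy alcohol (3S,5R; oxirane oxygen opposite O3)
Conditions: Ti(OiPr)4 (cat.), D-(−)-diethyl tartrate (cat.), t-BuOOH (decane), 4 Å MS, CH2Cl2, −20 °C
Reagents that add atoms: tert-butyl hydroperoxide, CC(C)(C)OO
Why: Sharpless asymmetric epoxidation: the allylic alkoxide and the peroxide bind the titanium tartrate complex, the D-(−)-tartrate directs syn oxygen transfer to the ring face opposite the C3 silyloxy group (the enantiomeric tartrate would serve the other face), and C5 (R) and C6 are thus set together under reagent control.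

Step 8
Reactants: 9 anti-epoxy alcohol
Product: 10 anti-epoxy aldehyde
Conditions: nPr4N[RuO4] (cat.), NMO, 4 Å MS, CH2Cl2, rt
Reagents that add atoms: none
Why: Ley–Griffith oxidation of a primary alcohol under neutral conditions; the formyl group hangs on the fully substituted C6, so no epimerisation is possible, and the epoxide and silyl ether are not attacked.

Step 9
Reactants: 10 anti-epoxy aldehyde; 11 triethyl 3-methyl-4-phosphonocrotonate
Product: 13 anti-5,6-epoxy C15 dienoate (3S,5R,6S; 7E,9E), via lithiated phosphonate 12 (not isolated)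
Conditions: 11, LiHMDS, THF–DMPU, −78 °C; then 10, −78 to 0 °C
Reagents that add atoms: LiHMDS, [Li+].C[Si](C)(C)[N-][Si](C)(C)C (lithium in 12 only)
Why: Horner–Wadsworth–Emmons olefination with a vinylogous phosphonoacetate: the stabilised anion and the bulky aldehyde should give the 7E alkene with mainly 9E geometry (any 9Z isomer is removed by chromatography), and the non-enolisable epoxy aldehyde keeps its three stereocentres.

Step 10
Reactants: 13 anti-5,6-epoxy C15 dienoate; 14 carbon dioxide
Product: 15 cis-fused 5,6-carbonate of the C15 dienoate (3S,5R,6S; 7E,9E)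
Conditions: Pd2(dba)3·CHCl3 (5 mol %), P(OiPr)3 (40 mol %), CO2 (1 atm), THF, rt to 40 °C
Reagents that add atoms: carbon dioxide (compound 14), O=C=O
Why: Zerovalent palladium carrying the small phosphite binds C7=C8 of 13 on the ring face opposite the oxirane oxygen and, helped by release of the epoxide strain, breaks the allylic C6–O bond with inversion to give an η3-allyl complex over C6–C8 and a C5 alkoxide, which adds to CO2 (new O5–C(=O) bond). The carbonate oxygen then attacks C6 anti to the metal (new C6–O bond) and frees the catalyst; the closest known reaction type is the palladium-catalysed union of vinyl epoxides with CO2 to cis vinyl carbonates, a Tsuji–Trost allylic substitution with an internally generated nucleophile that also works at tertiary allylic termini. The 1,3-dioxolan-2-one ring closes in 5-exo fashion on the near allyl terminus, whereas closure at C8 would need a seven-membered ring and, being reversible under the catalyst, should drain into the five-membered product. C6 is the only stereocentre remade, and it is controlled by the double inversion together with the short tether from O5, whose configuration was fixed in step 7 and which can reach only the top face, so the ring fusion must be cis and anti to O3. The step needs attack at C6 rather than C8, retention at C6 and no diene formation: the tether secures the first two, and the lack of hydrogen on C1, C5 and C9 rules out β-hydride loss from the allyl complex. The dienoate acceptor favours alkene binding by the electron-rich metal and suppresses uncatalysed ionisation at C6, so trans-diol or furanoid products of an acid-type opening should not arise.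

Step 11
Reactants: 15 5,6-carbonate dienoate
Product: 16 C15 dienetriol (3-O-TBS; free 5,6-cis-diol; C11 primary alcohol; 3S,5R,6S; 7E,9E)
Conditions: LiAlH4, Et2O, 0 °C; Na2SO4·10H2O quench
Reagents that add atoms: none
Why: Hydride reduction of ester and carbonate: LiAlH4 attacks only the two carbonyl carbons, so the dienoate gives the primary dienol, the carbonate falls apart to the free diol without breaking the C5–O or C6–O bond, all three stereocentres are retained, and the non-acidic quench spares the tertiary allylic alcohol.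

Step 12
Reactants: 16 C15 dienetriol
Product: 19 ring A C15 tributylphosphonium chloride, via allylic mesylate 17 (not isolated), via allylic chloride 18 (not isolated)
Conditions: MsCl, LiCl, 2,4,6-collidine, DMF, 0 °C; then PBu3, rt, same flask
Reagents that add atoms: tributylphosphine, CCCCP(CCCC)CCCC; lithium chloride, [Li+].[Cl-]; methanesulfonyl chloride, CS(=O)(=O)Cl (atoms in 17 only)
Why: Selective sulfonylation, SN2 chloride exchange and phosphine quaternisation: only the primary allylic hydroxyl is mesylated with the weak base collidine, chloride and then tributylphosphine displace at C11, and the acid-free medium should keep the ionisable C6 carbinol and the 9E alkene intact.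

Step 13
Reactants: 6 enol triflate; 20 (E)-3-methylpent-2-en-4-yn-1-ol
Product: 21 ring B C15 enynol (3'R; 9'E)
Conditions: Pd(PPh3)4 (5 mol %), CuI (10 mol %), Et3N, DMF, rt to 50 °C
Reagents that add atoms: none
Why: Sonogashira coupling: zerovalent palladium inserts into the vinyl C–O bond of the triflate, the copper acetylide of 20 transmetalates and reductive elimination forms the C6'–C7' bond, with the E alkene of 20 and C3' untouched.

Step 14
Reactants: 21 ring B C15 enynol
Product: 24 ring B C15 tributylphosphonium chloride, via allylic mesylate 22 (not isolated), via allylic chloride 23 (not isolated)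
Conditions: MsCl, LiCl, 2,4,6-collidine, DMF, 0 °C; then PBu3, rt, same flask
Reagents that add atoms: tributylphosphine, CCCCP(CCCC)CCCC; lithium chloride, [Li+].[Cl-]; methanesulfonyl chloride, CS(=O)(=O)Cl (atoms in 22 only)
Why: The same mesylation, chloride exchange and quaternisation sequence applies, and the strongly nucleophilic trialkylphosphine reacts at room temperature, which should avoid the E to Z drift at C9'=C10' to which acetylenic C15 salts are prone.

Step 15
Reactants: 24 ring B C15 phosphonium chloride; 25 (2E,4E,6E)-2,7-dimethylocta-2,4,6-trienedial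
Product: 27 all-E C25 pentaenynal, via allylic ylide 26 (not isolated)
Conditions: 25 (3 equiv), NaOMe, MeOH–CH2Cl2, 0 °C to rt, slow addition of base
Reagents that add atoms: none
Why: Wittig olefination: the allylic tributylphosphonium ylide is of the E-selective trialkyl type, its slow generation in the presence of excess symmetrical dialdehyde should limit reaction to one formyl group, and C11'=C12' should form trans.

Step 16
Reactants: 19 ring A C15 phosphonium chloride; 27 C25 pentaenynal
Product: 29 3,3'-bis-O-TBS ether of the target, via dienyl ylide 28 (not isolated)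
Conditions: NaOMe, MeOH–CH2Cl2, rt
Reagents that add atoms: none
Why: Wittig olefination: methoxide generates the tributylphosphonium ylide in the presence of 27, ylides of this trialkyl type favour the E alkene so C11=C12 should form trans, the tertiary hydroxyls need no protection under these conditions, and no stereocentre is touched.

Step 17
Reactants: 29 bis-silyl ether
Product: 30 target tetrol CNP0160593.2 (3S,5R,6S,3'R; all-E)
Conditions: TBAF, THF, rt
Reagents that add atoms: none
Why: Fluoride-induced cleavage of both secondary silyl ethers, driven by the strong Si–F bond, under non-acidic conditions that the polyene, the alkyne and the tertiary allylic C6 carbinol tolerate, so that the four stereocentres set earlier are delivered unchanged.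

Compound list
1 | ketoisophorone (2,6,6-trimethylcyclohex-2-ene-1,4-dione) | CC1=CC(=O)CC(C)(C)C1=O | starting material
2 | (6R)-levodione, (6R)-2,2,6-trimethylcyclohexane-1,4-dione | O=C1C(C)(C)CC(=O)C[C@H]1C | intermediate
3 | (4R,6R)-actinol, (4R,6R)-4-hydroxy-2,2,6-trimethylcyclohexanone (OH trans to the C6 methyl) | O=C1C(C)(C)C[C@H](O)C[C@H]1C | intermediate
4 | (4R,6R)-4-(tert-butyldimethylsilyloxy)-2,2,6-trimethylcyclohexanone | O=C1C(C)(C)C[C@H](O[Si](C)(C)C(C)(C)C)C[C@H]1C | intermediate
5 | lithium (4R)-4-(tert-butyldimethylsilyloxy)-2,6,6-trimethylcyclohex-1-enolate | CC1=C([O-])C(C)(C)C[C@H](O[Si](C)(C)C(C)(C)C)C1.[Li+] | intermediate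
6 | (4R)-4-(tert-butyldimethylsilyloxy)-2,6,6-trimethylcyclohex-1-enyl trifluoromethanesulfonate | CC1=C(OS(=O)(=O)C(F)(F)F)C(C)(C)C[C@H](O[Si](C)(C)C(C)(C)C)C1 | intermediate
7 | methyl (4R)-4-(tert-butyldimethylsilyloxy)-2,6,6-trimethylcyclohex-1-enecarboxylate | CC1=C(C(=O)OC)C(C)(C)C[C@H](O[Si](C)(C)C(C)(C)C)C1 | intermediate
8 | [(4R)-4-(tert-butyldimethylsilyloxy)-2,6,6-trimethylcyclohex-1-enyl]methanol | CC1=C(CO)C(C)(C)C[C@H](O[Si](C)(C)C(C)(C)C)C1 | intermediate
9 | [(1R,2R,4S)-4-(tert-butyldimethylsilyloxy)-1,2-epoxy-2,6,6-trimethylcyclohexyl]methanol (epoxide anti to OTBS) | OC[C@]1(O2)C(C)(C)C[C@H](O[Si](C)(C)C(C)(C)C)C[C@]12C | intermediate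
10 | (1S,2R,4S)-4-(tert-butyldimethylsilyloxy)-1,2-epoxy-2,6,6-trimethylcyclohexanecarbaldehyde | O=C[C@]1(O2)C(C)(C)C[C@H](O[Si](C)(C)C(C)(C)C)C[C@]12C | intermediate
11 | triethyl 3-methyl-4-phosphonocrotonate (E) | CCOC(=O)/C=C(C)/CP(=O)(OCC)OCC | starting material
12 | lithiated triethyl 3-methyl-4-phosphonocrotonate | [Li+].CCOC(=O)/C=C(C)/[CH-]P(=O)(OCC)OCC | intermediate
13 | ethyl (2E,4E)-5-[(1S,2R,4S)-4-(tert-butyldimethylsilyloxy)-1,2-epoxy-2,6,6-trimethylcyclohexyl]-3-methylpenta-2,4-dienoate (3S,5R,6S in carotenoid numbering) | CCOC(=O)/C=C(C)/C=C/[C@]1(O2)C(C)(C)C[C@H](O[Si](C)(C)C(C)(C)C)C[C@]12C | intermediate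
14 | carbon dioxide | O=C=O | starting material
15 | cis-fused cyclic 5,6-carbonate of ethyl (2E,4E)-5-[4-(tert-butyldimethylsilyloxy)-1,2-dihydroxy-2,6,6-trimethylcyclohexyl]-3-methylpenta-2,4-dienoate (3S,5R,6S; both carbonate oxygens anti to OTBS) | CCOC(=O)/C=C(C)/C=C/[C@]1(OC(=O)O2)C(C)(C)C[C@H](O[Si](C)(C)C(C)(C)C)C[C@]12C | intermediate
16 | (2E,4E)-5-[(1S,2R,4S)-4-(tert-butyldimethylsilyloxy)-1,2-dihydroxy-2,6,6-trimethylcyclohexyl]-3-methylpenta-2,4-dien-1-ol (cis-diol anti to OTBS) | OC/C=C(C)/C=C/[C@]1(O)C(C)(C)C[C@H](O[Si](C)(C)C(C)(C)C)C[C@@]1(C)O | intermediate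
17 | C11 methanesulfonate of 16 | CS(=O)(=O)OC/C=C(C)/C=C/[C@]1(O)C(C)(C)C[C@H](O[Si](C)(C)C(C)(C)C)C[C@@]1(C)O | intermediate
18 | C11 chloride corresponding to 16 | ClC/C=C(C)/C=C/[C@]1(O)C(C)(C)C[C@H](O[Si](C)(C)C(C)(C)C)C[C@@]1(C)O | intermediate
19 | tributyl{(2E,4E)-5-[(1S,2R,4S)-4-(tert-butyldimethylsilyloxy)-1,2-dihydroxy-2,6,6-trimethylcyclohexyl]-3-methylpenta-2,4-dienyl}phosphonium chloride | [Cl-].CCCC[P+](CCCC)(CCCC)C/C=C(C)/C=C/[C@]1(O)C(C)(C)C[C@H](O[Si](C)(C)C(C)(C)C)C[C@@]1(C)O | intermediate
20 | (E)-3-methylpent-2-en-4-yn-1-ol | C#C/C(C)=C/CO | starting material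
21 | (2E)-5-[(4R)-4-(tert-butyldimethylsilyloxy)-2,6,6-trimethylcyclohex-1-enyl]-3-methylpent-2-en-4-yn-1-ol | CC1=C(C#C/C(C)=C/CO)C(C)(C)C[C@H](O[Si](C)(C)C(C)(C)C)C1 | intermediate
22 | methanesulfonate of 21 | CC1=C(C#C/C(C)=C/COS(C)(=O)=O)C(C)(C)C[C@H](O[Si](C)(C)C(C)(C)C)C1 | intermediate
23 | allylic chloride corresponding to 21 | CC1=C(C#C/C(C)=C/CCl)C(C)(C)C[C@H](O[Si](C)(C)C(C)(C)C)C1 | intermediate
24 | tributyl{(2E)-5-[(4R)-4-(tert-butyldimethylsilyloxy)-2,6,6-trimethylcyclohex-1-enyl]-3-methylpent-2-en-4-ynyl}phosphonium chloride | CC1=C(C#C/C(C)=C/C[P+](CCCC)(CCCC)CCCC)C(C)(C)C[C@H](O[Si](C)(C)C(C)(C)C)C1.[Cl-] | intermediate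
25 | (2E,4E,6E)-2,7-dimethylocta-2,4,6-trienedial | O=C/C(C)=C/C=C/C=C(C)/C=O | starting material
26 | ylide of 24 | CC1=C(C#C/C(C)=C/[CH-][P+](CCCC)(CCCC)CCCC)C(C)(C)C[C@H](O[Si](C)(C)C(C)(C)C)C1 | intermediate
27 | (2E,4E,6E,8E,10E)-13-[(4R)-4-(tert-butyldimethylsilyloxy)-2,6,6-trimethylcyclohex-1-enyl]-2,7,11-trimethyltrideca-2,4,6,8,10-pentaen-12-ynal | CC1=C(C#C/C(C)=C/C=C/C(C)=C/C=C/C=C(C)/C=O)C(C)(C)C[C@H](O[Si](C)(C)C(C)(C)C)C1 | intermediate
28 | ylide of 19 | CCCC[P+](CCCC)(CCCC)[CH-]/C=C(C)/C=C/[C@]1(O)C(C)(C)C[C@H](O[Si](C)(C)C(C)(C)C)C[C@@]1(C)O | intermediate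
29 | (3S,5R,6S,3'R)-3,3'-bis(tert-butyldimethylsilyloxy)-7',8'-didehydro-5,6-dihydro-β,β-carotene-5,6-diol (all-E) | CC1=C(C#C/C(C)=C/C=C/C(C)=C/C=C/C=C(C)/C=C/C=C(C)/C=C/[C@]2(O)C(C)(C)C[C@H](O[Si](C)(C)C(C)(C)C)C[C@@]2(C)O)C(C)(C)C[C@H](O[Si](C)(C)C(C)(C)C)C1 | intermediate
30 | (3S,5R,6S,3'R)-7',8'-didehydro-5,6-dihydro-β,β-carotene-3,5,6,3'-tetrol (all-E), CNP0160593.2 | CC1=C(C#C/C(C)=C/C=C/C(C)=C/C=C/C=C(C)/C=C/C=C(C)/C=C/[C@]2(O)C(C)(C)C[C@H](O)C[C@@]2(C)O)C(C)(C)C[C@H](O)C1 | target

Total step count: 17. Longest linear sequence: 14 steps (steps 1–12, 16, 17).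

Steps most likely to fail

1. Step 10. Ionisation at the fully substituted C6 beside quaternary C1 may be too slow. The allyl complex may also collapse back, or drift to other oxygen heterocycles, faster than CO2 is captured.

2. Step 16. Ylide 28 carries a hydroxyl at C6 in the vinylogous β-position and could lose it before it meets the long, weakly electrophilic polyenal. Control of the C11=C12 geometry could also be poor.
The fallback sets out from 16 and 27, returns at 29 and also bypasses step 12. It reverses the polarity of the union. Compound 16 is oxidised with [Cu(MeCN)4]OTf, 2,2'-bipyridine, TEMPO and N-methylimidazole under air, a system that does not cleave glycols, to the dienal F2. Compound 27 is reduced with NaBH4 to the C25 alcohol F3. F3 is converted with NCS/Me2S (Corey–Kim chlorination) into the C25 chloride F4 and then with PBu3 into the C25 phosphonium chloride F5. NaOMe generates the C25 ylide F6 in the presence of F2, and the Wittig reaction gives 29.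

3. Step 13. Oxidative addition into the tetrasubstituted triflate next to the gem-dimethyl carbon may be slow enough for alkyne homocoupling to take over.
The fallback sets out from 4 and returns at 21. It uses addition followed by dehydration instead of cross-coupling. Enynol 20 is deprotonated twice with n-BuLi to the dilithio reagent F1, which adds to ketone 4 to give the propargylic carbinol F7, whose configuration at C6' is irrelevant. Ac2O/pyridine masks the primary hydroxyl as the acetate F8. POCl3/pyridine eliminates the tertiary hydroxyl towards C5', the only neighbouring carbon that bears hydrogen, to give the enyne acetate F9. K2CO3/MeOH then releases 21.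

Further compounds
F1 | step 13 | dilithiated (E)-3-methylpent-2-en-4-yn-1-ol | [Li+].[Li+].[C-]#C/C(C)=C/C[O-]
F2 | step 16 | (2E,4E)-5-[(1S,2R,4S)-4-(tert-butyldimethylsilyloxy)-1,2-dihydroxy-2,6,6-trimethylcyclohexyl]-3-methylpenta-2,4-dienal | O=C/C=C(C)/C=C/[C@]1(O)C(C)(C)C[C@H](O[Si](C)(C)C(C)(C)C)C[C@@]1(C)O
F3 | step 16 | C25 pentaenynol (primary alcohol from 27) | CC1=C(C#C/C(C)=C/C=C/C(C)=C/C=C/C=C(C)/CO)C(C)(C)C[C@H](O[Si](C)(C)C(C)(C)C)C1
F4 | step 16 | C25 pentaenynyl chloride | CC1=C(C#C/C(C)=C/C=C/C(C)=C/C=C/C=C(C)/CCl)C(C)(C)C[C@H](O[Si](C)(C)C(C)(C)C)C1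
F5 | step 16 | C25 tributylphosphonium chloride | CC1=C(C#C/C(C)=C/C=C/C(C)=C/C=C/C=C(C)/C[P+](CCCC)(CCCC)CCCC)C(C)(C)C[C@H](O[Si](C)(C)C(C)(C)C)C1.[Cl-]
F6 | step 16 | ylide of F5 | CC1=C(C#C/C(C)=C/C=C/C(C)=C/C=C/C=C(C)/[CH-][P+](CCCC)(CCCC)CCCC)C(C)(C)C[C@H](O[Si](C)(C)C(C)(C)C)C1
F7 | step 13 | (2E)-5-[(4R,6R)-4-(tert-butyldimethylsilyloxy)-1-hydroxy-2,2,6-trimethylcyclohexyl]-3-methylpent-2-en-4-yn-1-ol (carbinol centre undefined) | OC/C=C(C)/C#CC1(O)C(C)(C)C[C@H](O[Si](C)(C)C(C)(C)C)C[C@H]1C
F8 | step 13 | primary acetate of F7 | CC(=O)OC/C=C(C)/C#CC1(O)C(C)(C)C[C@H](O[Si](C)(C)C(C)(C)C)C[C@H]1C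
F9 | step 13 | acetate of 21 | CC1=C(C#C/C(C)=C/COC(C)=O)C(C)(C)C[C@H](O[Si](C)(C)C(C)(C)C)C1
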